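**Retrosynthetic overview**
1. Target 29 ⇒ acyclic enyne 27: the ten-membered ring is closed last by ethylene-mediated enyne metathesis/RCM, which forms C3=C4 and the C5=C16 methylene.
2. 27 ⇒ keto ester 26: the γ-lactone (C8–C17 bond, C8/C17 centres) comes from an intramolecular samarium Reformatsky reaction; C6–Cl from SN2 on a propargylic alcohol; C5≡C4 from ethynyl Grignard.
3. Ring-A oxygens ⇒ cyclohexa-11,13-diene 14 (OsO4, then OH-directed V/TBHP epoxidation); C2 carbinol ⇒ vinylation of neopentyl aldehyde 10.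
4. Key disconnection: cyclohexenone 10 ⇒ Diels–Alder of amino-siloxy diene 7 with (E)-2-methyl enal 5; the C9 stereocentre controls C1 and C10.
5. 5 ⇒ L-arabinose (supplies C6–C10 and the C7 and C9 oxygens). Ring order: cyclohexane → epoxide → lactone → ten-membered ring.

Assumption/notation: the target is taken exactly as drawn (3Z); locants are briarane numbers (ten-membered ring C1–C10, cyclohexane C1/C10–C14, C15 = Me on C1, C16 = CH2 on C5, C17/C18/C19 = lactone CH/Me/C=O, C20 = Me on C11); α = cyclohexane face of H-10 and C2, β = face of C15 and C9; 3 and 6 are taken as catalogue compounds.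

**Route**

Step 1
Reactants: 1 L-arabinose
Product: 2 3,4-O-isopropylidene-β-L-arabinopyranose
Conditions: Me2C(OMe)2, TsOH (cat.), DMF, rt
Reagents that add atoms: 2,2-dimethoxypropane COC(C)(C)OC
Why: Acid-catalysed acetalisation (thermodynamic acetonide) engages the only cis-vicinal diol of the pyranose (O3/O4) and leaves the lactol and 2-OH free; the three carbinol centres bought with L-arabinose become C9, C8 and C7.

Step 2
Reactants: 2 3,4-O-isopropylidene-β-L-arabinopyranose; 3 2-(triphenyl-λ5-phosphanylidene)propanal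
Product: 4 (2E,4S)-4-hydroxy-4-[(4R,5S)-5-(hydroxymethyl)-2,2-dimethyl-1,3-dioxolan-4-yl]-2-methylbut-2-enal
Conditions: PhMe, PhCO2H (cat.), 90 °C
Reagents that add atoms: none
Why: Wittig olefination of the open-chain aldehyde tautomer with the formyl-stabilised ylide gives the (E)-trisubstituted enal, the α-methyl group makes oxa-Michael re-closure by the freed C6-OH slow, and no stereocentre is touched.

Step 3
Reactants: 4 enal diol
Product: 5 (2E,4S)-4-acetoxy-4-[(4R,5S)-5-(acetoxymethyl)-2,2-dimethyl-1,3-dioxolan-4-yl]-2-methylbut-2-enal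
Conditions: Ac2O, pyridine, DMAP (cat.), CH2Cl2, 0 °C → rt
Reagents that add atoms: acetic anhydride CC(=O)OC(C)=O
Why: Plain O-acetylation; the C9 acetate is already a target group and the σ*-acceptor used for face control in step 5, while the primary acetate is a temporary cap.

Step 4
Reactants: 6 (E)-1-(dimethylamino)pent-1-en-3-one
Product: 7 (1E,3Z)-3-[(tert-butyldimethylsilyl)oxy]-N,N-dimethylpenta-1,3-dien-1-amine
Conditions: NaHMDS, THF, −78 °C; TBSCl, −78 °C → rt
Reagents that add atoms: tert-butyldimethylsilyl chloride CC(C)(C)[Si](C)(C)Cl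
Why: O-Silylation of the kinetic (Z)-sodium enolate of the vinylogous amide gives the 1-amino-3-siloxy diene (Rawal-type) whose 4-methyl group becomes C20.

Step 5
Reactants: 5 enal diacetate; 7 amino-siloxy diene
Product: 10 4-formyl-4,6-dimethylcyclohex-2-en-1-one carrying at C5 the (S)-acetoxy[(4R,5S)-5-(acetoxymethyl)-2,2-dimethyl-1,3-dioxolan-4-yl]methyl chain (briarane: C2 aldehyde, C12 ketone, 13-ene; C1 and C10 as in the target; C11 epimers), via silyl enol ether cycloadduct 8 (not isolated), via β-amino ketone 9 (not isolated)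
Conditions: 7 (1.5 equiv), PhMe, 80 °C, sealed tube; then 1 M HCl/THF, 0 °C
Reagents that add atoms: none
Why: Normal-demand Diels–Alder cycloaddition in which the amino terminus bonds to the formyl-bearing carbon and the methyl-bearing terminus to the β-carbon, suprafacial addition to the E-enal puts C2 and C9 trans, and, because A(1,3) strain with the C15 methyl holds C9–H in the alkene plane, the diene adds anti to the C9–OAc bond (Felkin–Anh-type) and so sets C1 and C10; acid then hydrolyses the silyl enol ether and β-eliminates dimethylamine.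

Step 6
Reactants: 10 enone aldehyde
Product: 11 C2 vinyl carbinol (2S; 1-hydroxyprop-2-en-1-yl group on C1; otherwise as 10)
Conditions: CH2=CHBr, CrCl2 (5 equiv), NiCl2 (1 mol %), DMF/THF, rt
Reagents that add atoms: vinyl bromide C=CBr
Why: Nozaki–Hiyama–Kishi vinylation is aldehyde-selective (enone and acetates untouched) and follows the Felkin–Anh model with the C10 branch anti to the incoming vinyl group, which passes the C15 methyl and gives the 2S carbinol.

Step 7
Reactants: 11 C2 vinyl carbinol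
Product: 12 C2 acetate of 11 (2,9,6-triacetate; C12 ketone, 13-ene)
Conditions: Ac2O, pyridine, DMAP (cat.), CH2Cl2, rt
Reagents that add atoms: acetic anhydride CC(=O)OC(C)=O
Why: O-Acetylation installs the C2 acetate of the target and removes the only free OH before the next steps.

Step 8
Reactants: 12 enone triacetate
Product: 13 C12 allylic alcohol (13-ene; C11 and C12 epimer mixture)
Conditions: NaBH4, CeCl3·7H2O, MeOH, −78 → −20 °C
Reagents that add atoms: none
Why: Luche 1,2-reduction of the enone; the new C12 centre and the C11 epimers do not matter because both carbons become sp2 in step 9.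

Step 9
Reactants: 13 allylic alcohol
Product: 14 cyclohexa-11,13-diene (C11 methyl on the diene; C1 and C10 as in the target)
Conditions: Ph2S[OC(CF3)2Ph]2 (Martin sulfurane), CH2Cl2, 0 °C → rt
Reagents that add atoms: none
Why: Dehydration with Martin sulfurane: the allylic alkoxysulfurane eliminates and only C11–H can be lost, giving the conjugated 11,13-diene.

Step 10
Reactants: 14 diene
Product: 15 11α,12α-diol (13-ene; Me-20 β)
Conditions: OsO4 (2 mol %), NMO (1.05 equiv), acetone/H2O, 0 °C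
Reagents that add atoms: osmium tetroxide (cat.) O=[Os](=O)(=O)=O; N-methylmorpholine N-oxide C[N+]1([O-])CCOCC1; water O
Why: Upjohn syn-dihydroxylation ([3+2] osmylation) takes the more electron-rich trisubstituted C11=C12 bond from the α-face, anti to the C9 branch on C10 and the C15 methyl, so the cis relation of 11-OH and 12-OH is guaranteed and both are α.

Step 11
Reactants: 15 diol
Product: 16 13α,14α-epoxy-11α,12α-diol
Conditions: VO(acac)2 (5 mol %), t-BuOOH, CH2Cl2, 0 °C → rt
Reagents that add atoms: tert-butyl hydroperoxide CC(C)(C)OO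
Why: Hydroxyl-directed vanadium-catalysed epoxidation of the allylic alcohol delivers oxygen syn to 12-OH (and 11-OH), giving the 13α,14α-epoxide, while the C3 vinyl group has no free allylic OH and is left alone.

Step 12
Reactants: 16 epoxy diol
Product: 17 12-O-acetate of 16 (2,9,12,6-tetraacetate; 11-OH free)
Conditions: Ac2O, pyridine, DMAP (cat.), CH2Cl2, rt
Reagents that add atoms: acetic anhydride CC(=O)OC(C)=O
Why: Acetylation of the secondary 12-OH gives the third target acetate; the tertiary 11-OH does not react.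

Step 13
Reactants: 17 tetraacetate
Product: 18 C6 primary alcohol (2,9,12-triacetate)
Conditions: [t-Bu2SnCl(OH)]2 (5 mol %), MeOH/THF, 30 °C
Reagents that add atoms: none
Why: Distannoxane-catalysed transesterification discriminates the unhindered primary acetate from the three hindered secondary acetates.

Step 14
Reactants: 18 primary alcohol
Product: 19 C6 aldehyde (formyl on the dioxolane carbon C7)
Conditions: Dess–Martin periodinane, pyridine, CH2Cl2, 0 °C → rt
Reagents that add atoms: none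
Why: Dess–Martin oxidation of the primary alcohol to the α-alkoxy aldehyde under buffered, non-epimerising conditions.

Step 15
Reactants: 19 aldehyde
Product: 20 C6 propargylic alcohols (1-hydroxyprop-2-yn-1-yl on C7; C6 epimers)
Conditions: HC≡CMgBr (3 equiv), THF, −78 °C
Reagents that add atoms: ethynylmagnesium bromide C#C[Mg]Br
Why: Grignard 1,2-addition to the aldehyde at −78 °C (acetates survive); the C6 epimer ratio is irrelevant because the carbinol is oxidised next.

Step 16
Reactants: 20 propargylic alcohols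
Product: 21 C6 ynone (propynoyl group on C7)
Conditions: Dess–Martin periodinane, CH2Cl2, rt
Reagents that add atoms: none
Why: Dess–Martin oxidation of both propargylic alcohol epimers to a single ynone.

Step 17
Reactants: 21 ynone
Product: 22 6,7-syn propargylic alcohol (C6-OH syn to O7 in the zigzag drawing)
Conditions: L-Selectride (2.2 equiv), THF, −78 °C
Reagents that add atoms: none
Why: Felkin–Anh-controlled reduction: the bulky hydride attacks anti to the C7–O bond of the dioxolane and gives the 6,7-syn propargylic alcohol, the epimer that direct alkynylation does not favour.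

Step 18
Reactants: 22 syn propargylic alcohol
Product: 23 C6 propargylic chloride (C6 as in the target; 7,8-acetonide)
Conditions: PPh3, Cl3CCOCCl3, CH2Cl2, 0 °C
Reagents that add atoms: hexachloroacetone ClC(Cl)(Cl)C(=O)C(Cl)(Cl)Cl
Why: Appel-type chlorination is an SN2 displacement with inversion, so the syn alcohol gives the C6 chloride anti to O7 as in the target, with little allenyl chloride from SN2′.

Step 19
Reactants: 23 chloride acetonide
Product: 24 7,8-diol (C7 as in the target; C8 carbinol from arabinose C3)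
Conditions: TFA/H2O, CH2Cl2, 0 °C
Reagents that add atoms: none
Why: Acid-catalysed acetal hydrolysis frees the 7,8-diol; the epoxide survives because it is flanked by the quaternary C1 and the electron-poor C12 acetate carbon.

Step 20
Reactants: 24 diol
Product: 25 C7 2-bromopropanoate (C8-OH free; CHBr epimers)
Conditions: MeCHBrCOBr (1.1 equiv), 2,4,6-collidine, CH2Cl2, −78 → −40 °C
Reagents that add atoms: 2-bromopropanoyl bromide CC(Br)C(=O)Br
Why: Regioselective O-acylation: C7-OH reacts because C8-OH is shielded by the C9 acetate and the cyclohexane; the bromine-bearing centre is used as a mixture because it becomes an enolate.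

Step 21
Reactants: 25 bromo ester
Product: 26 C8 ketone
Conditions: Dess–Martin periodinane, CH2Cl2, rt
Reagents that add atoms: none
Why: Dess–Martin oxidation of the remaining secondary alcohol to the C8 ketone under neutral conditions that do not enolise the α-acyloxy, β-chloro ketone.

Step 22
Reactants: 26 keto bromo ester
Product: 27 lactone enyne (γ-lactone C19–O–C7 with 8-OH and 17-Me; all stereocentres of the target present)
Conditions: SmI2 (2.2 equiv), THF, −78 °C; aq NH4Cl
Reagents that add atoms: none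
Why: Intramolecular samarium Reformatsky (aldol) reaction: the Sm(III) ester enolate formed from the C–Br bond adds to the C8 ketone through a chelated transition state that places the C9 branch trans to C6 and the methyl group trans to C9, which sets C8 and C17 and closes the γ-lactone.

Step 23
Reactants: 27 lactone enyne
Product: 29 CNP0331168.1 (target), via 2-substituted butadiene 28 (not isolated)
Conditions: Grubbs II (15 mol %), H2C=CH2 (1 atm), CH2Cl2, rt; then Ar purge, PhMe (1 mM), 80 °C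
Reagents that add atoms: ethylene C=C
Why: Enyne cross-metathesis with ethylene turns the alkyne into the 2-substituted butadiene, and ring-closing metathesis of its vinyl terminus with the C3 vinyl group then closes the ten-membered ring, where ring size and reversibility favour the Z C3=C4 alkene; no stereocentre is touched.

**Compound list**

1 | L-arabinose (pyranose form) | OC1[C@H](O)[C@@H](O)[C@@H](O)CO1 | starting material
2 | 3,4-O-isopropylidene-β-L-arabinopyranose | O[C@@H]1[C@H](O)[C@H]2OC(C)(C)O[C@H]2CO1 | intermediate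
3 | 2-(triphenyl-λ5-phosphanylidene)propanal | CC(C=O)=P(c1ccccc1)(c1ccccc1)c1ccccc1 | starting material
4 | (2E,4S)-4-hydroxy-4-[(4R,5S)-5-(hydroxymethyl)-2,2-dimethyl-1,3-dioxolan-4-yl]-2-methylbut-2-enal | O=C/C(C)=C/[C@H](O)[C@H]1OC(C)(C)O[C@H]1CO | intermediate
5 | (2E,4S)-4-acetoxy-4-[(4R,5S)-5-(acetoxymethyl)-2,2-dimethyl-1,3-dioxolan-4-yl]-2-methylbut-2-enal | O=C/C(C)=C/[C@H](OC(C)=O)[C@H]1OC(C)(C)O[C@H]1COC(C)=O | intermediate
6 | (E)-1-(dimethylamino)pent-1-en-3-one | CCC(=O)/C=C/N(C)C | starting material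
7 | (1E,3Z)-3-[(tert-butyldimethylsilyl)oxy]-N,N-dimethylpenta-1,3-dien-1-amine | CN(C)/C=C/C(O[Si](C)(C)C(C)(C)C)=C/C | intermediate
8 | Diels–Alder adduct: 2-(dimethylamino)-1,5-dimethyl-4-(TBSO)cyclohex-3-ene-1-carbaldehyde with the C9–C6 chain of 5 on C6 (C1, C10 as in target; C11, C14 mixtures) | O=C[C@@]1(C)C(N(C)C)C=C(O[Si](C)(C)C(C)(C)C)C(C)[C@@H]1[C@H](OC(C)=O)[C@H]2OC(C)(C)O[C@H]2COC(C)=O | intermediate
9 | β-amino ketone: 2-(dimethylamino)-1,5-dimethyl-4-oxocyclohexane-1-carbaldehyde with the same chain (C11, C14 mixtures) | O=C[C@@]1(C)C(N(C)C)CC(=O)C(C)[C@@H]1[C@H](OC(C)=O)[C@H]2OC(C)(C)O[C@H]2COC(C)=O | intermediate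
10 | enone aldehyde: 4-formyl-4,6-dimethylcyclohex-2-en-1-one with the (S)-acetoxy[(4R,5S)-5-(acetoxymethyl)-2,2-dimethyl-1,3-dioxolan-4-yl]methyl chain on C5 (C11 epimers) | O=C[C@@]1(C)C=CC(=O)C(C)[C@@H]1[C@H](OC(C)=O)[C@H]2OC(C)(C)O[C@H]2COC(C)=O | intermediate
11 | C2 vinyl carbinol (2S) of 10 | C=C[C@H](O)[C@@]1(C)C=CC(=O)C(C)[C@@H]1[C@H](OC(C)=O)[C@H]2OC(C)(C)O[C@H]2COC(C)=O | intermediate
12 | C2 acetate of 11 (enone triacetate) | C=C[C@H](OC(C)=O)[C@@]1(C)C=CC(=O)C(C)[C@@H]1[C@H](OC(C)=O)[C@H]2OC(C)(C)O[C@H]2COC(C)=O | intermediate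
13 | C12 allylic alcohol, 13-ene (C11/C12 epimers) | C=C[C@H](OC(C)=O)[C@@]1(C)C=CC(O)C(C)[C@@H]1[C@H](OC(C)=O)[C@H]2OC(C)(C)O[C@H]2COC(C)=O | intermediate
14 | cyclohexa-11,13-diene | C=C[C@H](OC(C)=O)[C@@]1(C)C=CC=C(C)[C@@H]1[C@H](OC(C)=O)[C@H]2OC(C)(C)O[C@H]2COC(C)=O | intermediate
15 | 11α,12α-diol, 13-ene | C=C[C@H](OC(C)=O)[C@@]1(C)C=C[C@@H](O)[C@@](C)(O)[C@@H]1[C@H](OC(C)=O)[C@H]2OC(C)(C)O[C@H]2COC(C)=O | intermediate
16 | 13α,14α-epoxy-11α,12α-diol | C=C[C@H](OC(C)=O)[C@@]1(C)[C@H]2O[C@H]2[C@@H](O)[C@@](C)(O)[C@@H]1[C@H](OC(C)=O)[C@H]2OC(C)(C)O[C@H]2COC(C)=O | intermediate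
17 | 2,9,12,6-tetraacetate (11-OH free; 7,8-acetonide) | C=C[C@H](OC(C)=O)[C@@]1(C)[C@H]2O[C@H]2[C@@H](OC(C)=O)[C@@](C)(O)[C@@H]1[C@H](OC(C)=O)[C@H]2OC(C)(C)O[C@H]2COC(C)=O | intermediate
18 | C6 primary alcohol | C=C[C@H](OC(C)=O)[C@@]1(C)[C@H]2O[C@H]2[C@@H](OC(C)=O)[C@@](C)(O)[C@@H]1[C@H](OC(C)=O)[C@H]2OC(C)(C)O[C@H]2CO | intermediate
19 | C6 aldehyde | C=C[C@H](OC(C)=O)[C@@]1(C)[C@H]2O[C@H]2[C@@H](OC(C)=O)[C@@](C)(O)[C@@H]1[C@H](OC(C)=O)[C@H]2OC(C)(C)O[C@H]2C=O | intermediate
20 | C6 propargylic alcohols (C6 epimers) | C=C[C@H](OC(C)=O)[C@@]1(C)[C@H]2O[C@H]2[C@@H](OC(C)=O)[C@@](C)(O)[C@@H]1[C@H](OC(C)=O)[C@H]2OC(C)(C)O[C@H]2C(O)C#C | intermediate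
21 | C6 ynone | C=C[C@H](OC(C)=O)[C@@]1(C)[C@H]2O[C@H]2[C@@H](OC(C)=O)[C@@](C)(O)[C@@H]1[C@H](OC(C)=O)[C@H]2OC(C)(C)O[C@H]2C(=O)C#C | intermediate
22 | 6,7-syn propargylic alcohol | C=C[C@H](OC(C)=O)[C@@]1(C)[C@H]2O[C@H]2[C@@H](OC(C)=O)[C@@](C)(O)[C@@H]1[C@H](OC(C)=O)[C@H]2OC(C)(C)O[C@H]2[C@H](O)C#C | intermediate
23 | C6 propargylic chloride, 7,8-acetonide | C=C[C@H](OC(C)=O)[C@@]1(C)[C@H]2O[C@H]2[C@@H](OC(C)=O)[C@@](C)(O)[C@@H]1[C@H](OC(C)=O)[C@H]2OC(C)(C)O[C@H]2[C@@H](Cl)C#C | intermediate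
24 | 7,8-diol | C=C[C@H](OC(C)=O)[C@@]1(C)[C@H]2O[C@H]2[C@@H](OC(C)=O)[C@@](C)(O)[C@@H]1[C@H](OC(C)=O)[C@@H](O)[C@@H](O)[C@@H](Cl)C#C | intermediate
25 | C7 2-bromopropanoate (CHBr epimers) | C=C[C@H](OC(C)=O)[C@@]1(C)[C@H]2O[C@H]2[C@@H](OC(C)=O)[C@@](C)(O)[C@@H]1[C@H](OC(C)=O)[C@@H](O)[C@@H](OC(=O)C(C)Br)[C@@H](Cl)C#C | intermediate
26 | C8 ketone | C=C[C@H](OC(C)=O)[C@@]1(C)[C@H]2O[C@H]2[C@@H](OC(C)=O)[C@@](C)(O)[C@@H]1[C@H](OC(C)=O)C(=O)[C@@H](OC(=O)C(C)Br)[C@@H](Cl)C#C | intermediate
27 | lactone enyne (C3 vinyl, C5≡C4 alkyne) | C=C[C@H](OC(C)=O)[C@@]1(C)[C@H]2O[C@H]2[C@@H](OC(C)=O)[C@@](C)(O)[C@@H]1[C@H](OC(C)=O)[C@]1(O)[C@@H](C)C(=O)O[C@H]1[C@@H](Cl)C#C | intermediate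
28 | lactone triene (buta-1,3-dien-2-yl on C6) | C=C[C@H](OC(C)=O)[C@@]1(C)[C@H]2O[C@H]2[C@@H](OC(C)=O)[C@@](C)(O)[C@@H]1[C@H](OC(C)=O)[C@]1(O)[C@@H](C)C(=O)O[C@H]1[C@@H](Cl)C(=C)C=C | intermediate
29 | CNP0331168.1 | C=C1/C=C\[C@H](OC(C)=O)[C@@]2(C)[C@H]3O[C@H]3[C@@H](OC(C)=O)[C@@](C)(O)[C@@H]2[C@H](OC(C)=O)[C@]2(O)[C@@H](C)C(=O)O[C@H]2[C@H]1Cl | target

**Totals and risks**

Total step count: 23. Longest linear sequence: 22 steps (L-arabinose 1 to 29 through steps 1–3 and 5–23).

Steps most likely to fail: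

Step 5 (key cycloaddition): the trisubstituted enal and a 4-substituted diene are both hindered, and the face selectivity rests on a stereoelectronic model. Fallback, from 5 back to 10: pent-1-en-3-one is silylated (TESOTf, Et3N) to (Z)-triethyl(penta-1,3-dien-3-yloxy)silane F1. A Lewis-acid-promoted Diels–Alder reaction of 5 with this diene (Me2AlCl, CH2Cl2, −78 °C) gives, with the same regiochemistry and face bias, the cyclohexene triethylsilyl enol ether F2. Saegusa–Ito oxidation (Pd(OAc)2, MeCN) then introduces the C13=C14 bond and returns to enone 10.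

Step 22 (lactone): SmI2 may instead cleave the α-acyloxy ketone, or the C8 epimer ratio may be poor. Fallback, from diol 24 back to 27: mono-silylation (TESCl, imidazole, −20 °C) gives the C7 triethylsilyl ether F3, and Dess–Martin oxidation gives the C8 ketone F4. A MgBr2·OEt2-promoted Mukaiyama aldol addition of commercial 1-methoxy-1-(trimethylsilyloxy)prop-1-ene gives the β-hydroxy methyl ester F5. HF·pyridine removes the silyl group to give the hydroxy ester F6, which lactonises in the same flask to 27.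

Step 23 (ring closure): the ten-membered ring may not close from the rigid lactone, or may give E/Z mixtures. Fallback, from chloride 23 back to 29: the same ethylene/Grubbs II sequence is run before the lactone exists. It gives the triene acetonide F7 and from it the ten-membered acetonide F8, with the cis-dioxolane acting as a turn element. Acetal hydrolysis then gives the macrocyclic diol F9, C7 acylation with 2-bromopropanoyl bromide gives the bromo ester F10, Dess–Martin oxidation gives the macrocyclic ketone F11, and the samarium Reformatsky closure of the lactone on the preformed ring gives 29.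

Further compounds
F1 | step 5 | (Z)-triethyl(penta-1,3-dien-3-yloxy)silane | C=C/C(O[Si](CC)(CC)CC)=C/C
F2 | step 5 | 1,5-dimethyl-4-(triethylsilyloxy)cyclohex-3-ene-1-carbaldehyde with the chain of 10 on C6 (C11 epimers) | O=C[C@@]1(C)CC=C(O[Si](CC)(CC)CC)C(C)[C@@H]1[C@H](OC(C)=O)[C@H]2OC(C)(C)O[C@H]2COC(C)=O
F3 | step 22 | C7 triethylsilyl ether of diol 24 | C=C[C@H](OC(C)=O)[C@@]1(C)[C@H]2O[C@H]2[C@@H](OC(C)=O)[C@@](C)(O)[C@@H]1[C@H](OC(C)=O)[C@@H](O)[C@@H](O[Si](CC)(CC)CC)[C@@H](Cl)C#C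
F4 | step 22 | C8 ketone with C7 triethylsilyl ether | C=C[C@H](OC(C)=O)[C@@]1(C)[C@H]2O[C@H]2[C@@H](OC(C)=O)[C@@](C)(O)[C@@H]1[C@H](OC(C)=O)C(=O)[C@@H](O[Si](CC)(CC)CC)[C@@H](Cl)C#C
F5 | step 22 | C8 tertiary alcohol bearing the methyl propanoate side chain (C17) and the C7 triethylsilyl ether | C=C[C@H](OC(C)=O)[C@@]1(C)[C@H]2O[C@H]2[C@@H](OC(C)=O)[C@@](C)(O)[C@@H]1[C@H](OC(C)=O)[C@](O)([C@@H](C)C(=O)OC)[C@@H](O[Si](CC)(CC)CC)[C@@H](Cl)C#C
F6 | step 22 | desilylated 7,8-dihydroxy methyl ester (not isolated) | C=C[C@H](OC(C)=O)[C@@]1(C)[C@H]2O[C@H]2[C@@H](OC(C)=O)[C@@](C)(O)[C@@H]1[C@H](OC(C)=O)[C@](O)([C@@H](C)C(=O)OC)[C@@H](O)[C@@H](Cl)C#C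
F7 | step 23 | triene acetonide (buta-1,3-dien-2-yl on C6; not isolated) | C=C[C@H](OC(C)=O)[C@@]1(C)[C@H]2O[C@H]2[C@@H](OC(C)=O)[C@@](C)(O)[C@@H]1[C@H](OC(C)=O)[C@H]2OC(C)(C)O[C@H]2[C@@H](Cl)C(=C)C=C
F8 | step 23 | ten-membered 7,8-acetonide (3Z-ene, 5(16)-methylene, 6-Cl) | C=C1/C=C\[C@H](OC(C)=O)[C@@]2(C)[C@H]3O[C@H]3[C@@H](OC(C)=O)[C@@](C)(O)[C@@H]2[C@H](OC(C)=O)[C@H]2OC(C)(C)O[C@H]2[C@H]1Cl
F9 | step 23 | macrocyclic 7,8-diol | C=C1/C=C\[C@H](OC(C)=O)[C@@]2(C)[C@H]3O[C@H]3[C@@H](OC(C)=O)[C@@](C)(O)[C@@H]2[C@H](OC(C)=O)[C@@H](O)[C@@H](O)[C@H]1Cl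
F10 | step 23 | macrocyclic C7 2-bromopropanoate (CHBr epimers) | C=C1/C=C\[C@H](OC(C)=O)[C@@]2(C)[C@H]3O[C@H]3[C@@H](OC(C)=O)[C@@](C)(O)[C@@H]2[C@H](OC(C)=O)[C@@H](O)[C@@H](OC(=O)C(C)Br)[C@H]1Cl
F11 | step 23 | macrocyclic C8 ketone | C=C1/C=C\[C@H](OC(C)=O)[C@@]2(C)[C@H]3O[C@H]3[C@@H](OC(C)=O)[C@@](C)(O)[C@@H]2[C@H](OC(C)=O)C(=O)[C@@H](OC(=O)C(C)Br)[C@H]1Cl
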